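**Retrosynthetic overview**

The target is 8,3'-dihydroxy-6,7,4',5'-tetramethoxyflavone; both benzene rings are bought with their oxygen pattern in place and only the pyranone (ring C) is built.
The last ring-forming disconnection is the C4–C4a bond, made by intramolecular Friedel–Crafts acylation of a (Z)-3-aryl-3-aryloxyacrylic acid. It rests on ring A: C4a is ortho to O1 and para to the C7 methoxy, and the other carbon ortho to O1 (C8) is already oxygenated, so a 2,3,4-trioxygenated phenol ether offers a single free ortho carbon.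
Before that, the O1–C2 bond comes from conjugate addition of the ring-A phenol to a ring-B arylpropiolate, whose ester carbon (the later C4) is supplied by di-tert-butyl dicarbonate.
The phenol comes from 2-hydroxy-3,4-dimethoxybenzaldehyde (tosylation, Baeyer–Villiger) and the alkyne from 3-hydroxy-4,5-dimethoxybenzaldehyde (tosylation, Ohira–Bestmann); both tosylates are removed in the last step.

Key step: step 9

Remark on the chemistry: the target is achiral, Ts stands for 4-methylbenzenesulfonyl, and aldehydes 1 and 5 are taken as purchasable.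

**Route**

Step 1
Reactants: 1 2-hydroxy-3,4-dimethoxybenzaldehyde
Product: 2 3,4-dimethoxy-2-(tosyloxy)benzaldehyde
Conditions: TsCl, Et3N, cat. DMAP, CH2Cl2, 0 °C to rt
Reagents that add atoms: 4-methylbenzenesulfonyl chloride (TsCl), Cc1ccc(cc1)S(Cl)(=O)=O
Why: DMAP-catalysed O-sulfonylation of the phenol masks the future C8 hydroxyl as a sulfonate, which should not migrate to a neighbouring oxygen and withstands peracid, mild base and strong acid.

Step 2
Reactants: 2 3,4-dimethoxy-2-(tosyloxy)benzaldehyde
Product: 3 3,4-dimethoxy-2-(tosyloxy)phenyl formate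
Conditions: mCPBA, CH2Cl2, 0 °C to rt
Reagents that add atoms: 3-chloroperbenzoic acid (mCPBA), OOC(=O)c1cccc(Cl)c1
Why: In this Baeyer–Villiger oxidation the aryl group of the Criegee adduct should migrate in preference to hydride, because the ring carries a methoxy group para to the formyl carbon, giving the aryl formate.

Step 3
Reactants: 3 3,4-dimethoxy-2-(tosyloxy)phenyl formate
Product: 4 3,4-dimethoxy-2-(tosyloxy)phenol (hydroxyl at C1, OTs at C2, methoxy at C3 and C4)
Conditions: cat. HCl, MeOH, rt
Reagents that add atoms: none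
Why: Acid-catalysed transesterification removes the labile formyl group as methyl formate, while the acid-inert aryl sulfonate stays and no phenoxide is generated next to it.

Step 4
Reactants: 5 3-hydroxy-4,5-dimethoxybenzaldehyde
Product: 6 3,4-dimethoxy-5-(tosyloxy)benzaldehyde
Conditions: TsCl, Et3N, cat. DMAP, CH2Cl2, 0 °C to rt
Reagents that add atoms: 4-methylbenzenesulfonyl chloride (TsCl), Cc1ccc(cc1)S(Cl)(=O)=O
Why: The same O-sulfonylation masks the future C3' hydroxyl with a group that tolerates the amide base and the acids used later.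

Step 5
Reactants: 6 3,4-dimethoxy-5-(tosyloxy)benzaldehyde
Product: 7 5-ethynyl-2,3-dimethoxyphenyl 4-methylbenzenesulfonate
Conditions: dimethyl (1-diazo-2-oxopropyl)phosphonate, K2CO3, MeOH, 0 °C to rt
Reagents that add atoms: dimethyl (1-diazo-2-oxopropyl)phosphonate (Ohira–Bestmann reagent), COP(=O)(OC)C(=[N+]=[N-])C(C)=O
Why: In this Ohira–Bestmann (Seyferth–Gilbert) homologation methoxide deacylates the reagent to the diazomethylphosphonate anion, which olefinates the aldehyde, and loss of N2 with a 1,2-hydride shift of the alkylidene carbene gives the terminal alkyne, the aryl sulfonate being expected to resist methanolysis at or below room temperature.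

Step 6
Reactants: 7 5-ethynyl-2,3-dimethoxyphenyl 4-methylbenzenesulfonate; 8 di-tert-butyl dicarbonate
Product: 10 tert-butyl 3-[3,4-dimethoxy-5-(tosyloxy)phenyl]prop-2-ynoate, via lithium arylacetylide 9 (not isolated)
Conditions: LiN(SiMe3)2, THF, −78 °C; then 8, −78 to 0 °C; aqueous work-up
Reagents that add atoms: di-tert-butyl dicarbonate (8), CC(C)(C)OC(=O)OC(=O)OC(C)(C)C
Why: The hindered silylamide deprotonates only the terminal alkyne without attacking the sulfonate sulfur, and C-acylation of the lithium acetylide by the dicarbonate, a standard route to tert-butyl arylpropiolates, installs the carbon that becomes C4.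

Step 7
Reactants: 4 3,4-dimethoxy-2-(tosyloxy)phenol; 10 tert-butyl 3-[3,4-dimethoxy-5-(tosyloxy)phenyl]prop-2-ynoate
Product: 11 tert-butyl (Z)-3-[3,4-dimethoxy-2-(tosyloxy)phenoxy]-3-[3,4-dimethoxy-5-(tosyloxy)phenyl]prop-2-enoate
Conditions: Cs2CO3 (0.5 equiv), DMF, 60 °C
Reagents that add atoms: none
Why: Base-mediated oxa-Michael addition of the phenoxide to the aryl-bearing carbon of the propiolate, with protonation of the allenolate anti to the incoming oxygen, should form the O1–C2 bond and give mainly the Z enol ether (aryloxy cis to the ester), while substoichiometric carbonate in an aprotic solvent spares the tert-butyl ester and both sulfonates.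

Step 8
Reactants: 11 tert-butyl (Z)-3-[3,4-dimethoxy-2-(tosyloxy)phenoxy]-3-[3,4-dimethoxy-5-(tosyloxy)phenyl]prop-2-enoate
Product: 12 (Z)-3-[3,4-dimethoxy-2-(tosyloxy)phenoxy]-3-[3,4-dimethoxy-5-(tosyloxy)phenyl]prop-2-enoic acid
Conditions: TFA/CH2Cl2 (1:4), 0 °C to rt, anhydrous; evaporate with toluene
Reagents that add atoms: none
Why: Acidolysis of the tert-butyl ester by E1-type loss of isobutene frees the carboxylic acid under water-free conditions in which the β-aryloxyacrylate (a vinylogous carbonate) and the sulfonates should be stable.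

Step 9
Reactants: 12 (Z)-3-[3,4-dimethoxy-2-(tosyloxy)phenoxy]-3-[3,4-dimethoxy-5-(tosyloxy)phenyl]prop-2-enoic acid
Product: 13 6,7-dimethoxy-2-[3,4-dimethoxy-5-(tosyloxy)phenyl]-8-(tosyloxy)-4H-chromen-4-one (8,3'-bis(tosyloxy)-6,7,4',5'-tetramethoxyflavone)
Conditions: P2O5/MeSO3H (7.7 wt% P2O5, Eaton's reagent), rt, warming to 45 °C if needed; pour onto ice
Reagents that add atoms: none
Why: In P2O5/MeSO3H the carboxyl group of 12 becomes a mixed anhydride or acylium ion that attacks the one unsubstituted carbon ortho to the ether oxygen of the aryloxy ring in an electrophilic aromatic substitution, and loss of a proton gives the 4-pyranone; this is an intramolecular Friedel–Crafts acylation of the Ruhemann type (cycloacylation of a β-aryloxycinnamic acid). Ring C (O1, C2, C3, C4, C4a, C8a) is closed as a six-membered ring at the C4–C4a bond by C-acylation of ring A. No stereocentre is formed; the Z enol ether (carboxyl cis to the aryloxy group) is the isomer that can close, and any E isomer should equilibrate to it by reversible protonation at C3 through an oxocarbenium ion stabilised by the ether oxygen and ring B. The step needs regioselectivity on ring A, which the substrate fixes because the other carbon ortho to O1 carries the sulfonate oxygen, and the attacked carbon is activated by O1 (ortho) and by the future C7 methoxy (para). It also needs six-membered closure onto ring A to outrun five-membered closure onto ring B (an indenone from the E isomer), which the Z geometry set in step 7 and the higher nucleophilicity of the ring-A carbon should secure. Both sulfonates are inert to the acid and sit meta to the reacting carbon, so the two hydroxyls stay masked.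

Step 10
Reactants: 13 6,7-dimethoxy-2-[3,4-dimethoxy-5-(tosyloxy)phenyl]-8-(tosyloxy)-4H-chromen-4-one
Product: 14 8-hydroxy-2-(3-hydroxy-4,5-dimethoxyphenyl)-6,7-dimethoxy-4H-chromen-4-one (target)
Conditions: K2CO3, MeOH, reflux, N2; acidic work-up
Reagents that add atoms: none
Why: Methoxide generated by the carbonate attacks the sulfur of each aryl sulfonate (transesterification at sulfur) and releases the two phenoxides, a standard cleavage of aryl tosylates that should leave the four methyl ethers untouched, and acidification returns the free phenols.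

**Compound list**

1 | 2-hydroxy-3,4-dimethoxybenzaldehyde | COc1ccc(C=O)c(O)c1OC | starting material
2 | 3,4-dimethoxy-2-(tosyloxy)benzaldehyde | COc1ccc(C=O)c(OS(=O)(=O)c2ccc(C)cc2)c1OC | intermediate
3 | 3,4-dimethoxy-2-(tosyloxy)phenyl formate | COc1ccc(OC=O)c(OS(=O)(=O)c2ccc(C)cc2)c1OC | intermediate
4 | 3,4-dimethoxy-2-(tosyloxy)phenol | COc1ccc(O)c(OS(=O)(=O)c2ccc(C)cc2)c1OC | intermediate
5 | 3-hydroxy-4,5-dimethoxybenzaldehyde | COc1cc(C=O)cc(O)c1OC | starting material
6 | 3,4-dimethoxy-5-(tosyloxy)benzaldehyde | COc1cc(C=O)cc(OS(=O)(=O)c2ccc(C)cc2)c1OC | intermediate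
7 | 5-ethynyl-2,3-dimethoxyphenyl 4-methylbenzenesulfonate | COc1cc(C#C)cc(OS(=O)(=O)c2ccc(C)cc2)c1OC | intermediate
8 | di-tert-butyl dicarbonate | CC(C)(C)OC(=O)OC(=O)OC(C)(C)C | starting material
9 | lithium [3,4-dimethoxy-5-(tosyloxy)phenyl]acetylide | COc1cc(C#C[Li])cc(OS(=O)(=O)c2ccc(C)cc2)c1OC | intermediate
10 | tert-butyl 3-[3,4-dimethoxy-5-(tosyloxy)phenyl]prop-2-ynoate | COc1cc(C#CC(=O)OC(C)(C)C)cc(OS(=O)(=O)c2ccc(C)cc2)c1OC | intermediate
11 | tert-butyl (Z)-3-[3,4-dimethoxy-2-(tosyloxy)phenoxy]-3-[3,4-dimethoxy-5-(tosyloxy)phenyl]prop-2-enoate | CC(C)(C)OC(=O)/C=C(\Oc1ccc(OC)c(OC)c1OS(=O)(=O)c1ccc(C)cc1)c1cc(OC)c(OC)c(OS(=O)(=O)c2ccc(C)cc2)c1 | intermediate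
12 | (Z)-3-[3,4-dimethoxy-2-(tosyloxy)phenoxy]-3-[3,4-dimethoxy-5-(tosyloxy)phenyl]prop-2-enoic acid | OC(=O)/C=C(\Oc1ccc(OC)c(OC)c1OS(=O)(=O)c1ccc(C)cc1)c1cc(OC)c(OC)c(OS(=O)(=O)c2ccc(C)cc2)c1 | intermediate
13 | 6,7-dimethoxy-2-[3,4-dimethoxy-5-(tosyloxy)phenyl]-8-(tosyloxy)-4H-chromen-4-one | COc1cc(-c2cc(=O)c3cc(OC)c(OC)c(OS(=O)(=O)c4ccc(C)cc4)c3o2)cc(OS(=O)(=O)c2ccc(C)cc2)c1OC | intermediate
14 | 8-hydroxy-2-(3-hydroxy-4,5-dimethoxyphenyl)-6,7-dimethoxy-4H-chromen-4-one | COc1cc(-c2cc(=O)c3cc(OC)c(OC)c(O)c3o2)cc(O)c1OC | target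

**Step count**

Total: 10 steps. Longest linear sequence: 7 steps (1 → 2 → 3 → 4 → 11 → 12 → 13 → 14; the branch 5 → 6 → 7 → 10 → 11 → 12 → 13 → 14 is equally long).

**Steps most likely to fail**

Step 7 (oxa-Michael addition). The phenoxide is hindered and made less nucleophilic by the ortho sulfonate, and the propiolate carries an electron-rich aryl group, so the addition may be slow and reversible. On prolonged heating a sulfonyl group could also be transferred between phenoxide oxygens. Fallback: the reversible addition is replaced by an irreversible substitution at a vinylic carbon. Setting out from 10, hydroiodination (NaI, AcOH 2 equiv, MeCN, 80 °C; anti addition) should give tert-butyl (Z)-3-iodo-3-[3,4-dimethoxy-5-(tosyloxy)phenyl]prop-2-enoate F1. Ullmann-type vinyl C–O coupling of F1 with phenol 4 (copper iodide CuI, N,N-dimethylglycine, Cs2CO3, dioxane, 80 °C), which proceeds with retention of the double-bond geometry, comes back to the route at 11.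

Step 9 (cycloacylation, key step). In the strong acid, protonation at C3 may lead to loss of CO2 from the carboxyl group or to hydrolytic cleavage of the enol ether before acylation occurs. Five-membered closure onto ring B from the E isomer may also compete. Fallback: ring C is closed at O1–C2 instead, through a chalcone. Setting out from phenol 4, C-acetylation ortho to the hydroxyl (AcOH, BF3·OEt2, 90 °C; Friedel–Crafts/Fries) should give 1-[2-hydroxy-4,5-dimethoxy-3-(tosyloxy)phenyl]ethan-1-one F2. Acid-mediated Claisen–Schmidt condensation of F2 with aldehyde 6 (BF3·OEt2, dioxane, rt) should give (E)-1-[2-hydroxy-4,5-dimethoxy-3-(tosyloxy)phenyl]-3-[3,4-dimethoxy-5-(tosyloxy)phenyl]prop-2-en-1-one F3. Oxidative cyclisation of F3 (cat. I2, DMSO, 120 °C) comes back to the route at 13.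

Step 10 (double sulfonate cleavage). Methoxide may open the pyranone by attack at C2, the hindered ring-B sulfonate on an electron-rich ring may cleave incompletely, and the liberated phenoxide may be re-methylated by the methyl sulfonate that forms. Fallback: the base treatment is moved in front of the ring closure, so that base never meets the pyranone. Setting out from acid 12, KOH in aqueous EtOH at reflux (the carboxylate shields the acrylate from alkoxide, as in the classical saponification of β-aryloxycinnamates) should cleave both sulfonates and give (Z)-3-(2-hydroxy-3,4-dimethoxyphenoxy)-3-(3-hydroxy-4,5-dimethoxyphenyl)prop-2-enoic acid F4. Cycloacylation of F4 in P2O5/MeSO3H at rt, which tolerates free phenols, comes back to the route at 14.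

**Further compounds**

F1 | step 7 | tert-butyl (Z)-3-iodo-3-[3,4-dimethoxy-5-(tosyloxy)phenyl]prop-2-enoate | CC(C)(C)OC(=O)/C=C(\I)c1cc(OC)c(OC)c(OS(=O)(=O)c2ccc(C)cc2)c1
F2 | step 9 | 1-[2-hydroxy-4,5-dimethoxy-3-(tosyloxy)phenyl]ethan-1-one | COc1cc(C(C)=O)c(O)c(OS(=O)(=O)c2ccc(C)cc2)c1OC
F3 | step 9 | (E)-1-[2-hydroxy-4,5-dimethoxy-3-(tosyloxy)phenyl]-3-[3,4-dimethoxy-5-(tosyloxy)phenyl]prop-2-en-1-one | COc1cc(C(=O)/C=C/c2cc(OC)c(OC)c(OS(=O)(=O)c3ccc(C)cc3)c2)c(O)c(OS(=O)(=O)c2ccc(C)cc2)c1OC
F4 | step 10 | (Z)-3-(2-hydroxy-3,4-dimethoxyphenoxy)-3-(3-hydroxy-4,5-dimethoxyphenyl)prop-2-enoic acid | OC(=O)/C=C(\Oc1ccc(OC)c(OC)c1O)c1cc(OC)c(OC)c(O)c1
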